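Temperature is what separates these flasks: the charge and the time are the same, set at −5 °C, 25 °C, 55 °C and 85 °C.

    substrate → intermediate A (k1 = 0.00636 /s, Ea1 = 91.0 kJ/mol)
    crystals ⇌ target, rate k2*(cs2 - [target]) while solid is left; crystals form when [target] > cs2 (cs2 = 1.8 mM, k2 = 0.136 /s)
    target ⇌ isomer of the product (K3 = 0.668, k3 = 0.0458 /s, Ea3 = 90.0 kJ/mol, ΔH3 = −61.0 kJ/mol)
    intermediate A ⇌ target (K4 = 0.98, k4 = 0.00902 /s, Ea4 = 78.0 kJ/mol, ΔH4 = −26.0 kJ/mol)
    substrate + target → side product (k5 = 0.0904 /M/s, Ea5 = 40.0 kJ/mol)
    reagent + intermediate A ⇌ intermediate B (K6 = 19.1 /M, k6 = 0.177 /M/s, Ea6 = 64.0 kJ/mol, ΔH6 = −15.0 kJ/mol)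
    (constants at 25 °C)

| setting | summer | midnight | spring | autumn |
|---|---|---|---|---|
| substrate | 0.050 M | 0.050 M | 0.050 M | 0.050 M |
| reagent | 0.0750 M | 0.0750 M | 0.0750 M | 0.0750 M |
| temperature | −5 °C | 55 °C | 85 °C | 25 °C |
| time | 15 min | 15 min | 15 min | 15 min |

- percentages count the substrate that a species holds: one side product counts as two
- target is meant together with its crystals
- solid, in amounts per volume of the solution: crystals
- the list of constants is for 25 °C, to be carried to other temperatures by the activation energies and enthalpies

* the flask with the highest amount of target, in percent of the substrate charged ("all alike" if they lie within 1.5 percentage points) (summer / midnight / spring / autumn / all alike)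
* final target, as a percentage of the substrate charged, in summer
* final target, as a percentage of the substrate charged, in midnight
* final target, as a percentage of the substrate charged, in spring
* final target, as a percentage of the substrate charged, in autumn

The substrate is the limiting reagent, so I wrote the balance of its charge:

charge = target + intermediate A + intermediate B + isomer of the product + side product

The bench rule says that crystals pull the equilibria across, so a flask loses one saturated solution. That rule promised 96.4% of target in a flask that crystallises. But while solid stands, c(target) sits near 1.8 mM, and the reversible steps then keep their companions in solution: c(isomer of the product) = K3·cs2, c(intermediate A) = cs2/K4 and c(intermediate B) = K6·c(reagent)·c(intermediate A). I took the reagent at its charge and carried each constant to temperature by its enthalpy.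

H = (cs2/cA)·(K3 + (1 + K6·cB)/K4)

At midnight this gave 17.7%. This hold-back is the share of the charge that the companions of a saturated solution keep away from the target. In spring it rose to 32.4%, and in autumn it was 11.3%. The bracket, a ratio of given numbers, shows where the bench rule stops: it is 3.15 in autumn, so the companions are not a small correction. For the two hot flasks I expected the balance to be reached, so:

midnight: target = 1 − H = 82.3%
spring: target = 1 − H = 67.6%

Autumn needed two deductions. With c(target) near saturation, the selectivity factor gives side product of about 2·k5·cs2/k1 = 5.12%. The step from intermediate A to intermediate B is not fast against k4: it goes forward at 0.0133 /s and back at 0.00927 /s, with k4 at 0.00902 /s. So I treated intermediate A and intermediate B as a coupled pool that drains through k4, and its slower decay rate is 0.00292 /s. That allows 2.63 lifetimes, so a share exp(−n) of the pool stays behind. I left aside the minutes the substrate takes to feed the pool, so this share is a low estimate.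

autumn: target = 76.3%

In summer the rule does not apply. There k1 falls to 0.00628 /min and k4 to 0.0160 /min. The start of a chain of two steps then gives

summer: target ≈ 0.5·k1·k4·t² = 1.13%

This is less than the saturation share of 3.60%, so I expected no crystals and no use for H. My choice was midnight.

The forecast also chose midnight, with 0.65% in summer, 80.5% at midnight, 68.3% in spring and 73% in autumn, where its figure lies below mine. Its grounds were that "Midnight reaches the crystal-driven equilibrium".

The simulation gave 0.537% in summer, 81.2% at midnight, 68.1% in spring and 75.5% in autumn, so midnight led, as the forecast said. At midnight the flask was at rest early: its target already stood at 81.2% after 7.50 min, and its companions finally held 17.3% against a hold-back of 17.7%. The neighbour like summer but kept at 20 °C has a hold-back of 11.6%. After 15.0 min its companions still held 34.7%, and its target, crystals counted, was 55.2%.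

All constants stand for no real mixture; the result is computed.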